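## Retrosynthetic overview

1. Cut the bond between ring A (C3′ of the chalcone) and the diarylmethine carbon: asymmetric Friedel–Crafts 1,6-addition of cardamonin 10 to the vinyl para-quinone methide 11 generated from diol 9. This is the new step and sets the R centre.
2. Cut the chain C2=C3 alkene of 9: cross-metathesis of homoallylic alcohol 4 with aryl vinyl carbinol 8.
3. Cut the carbinol C–C bond of 4: organocatalytic allylboration of 3-phenylpropanal 1 sets the S centre, the first stereocentre of the route.
4. 8 comes from 4-hydroxybenzaldehyde 5 and vinylmagnesium bromide 6; its carbinol centre is left uncontrolled because it is erased on ionisation.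
5. No ring is formed in the route; all three benzene rings are bought.

## Assumptions

- Descriptors read from the SMILES: diarylmethine carbon R, carbinol carbon S (C1 and C5 of the hept-2-enyl substituent).
- Cardamonin 10 is treated as a purchased, achiral starting material.
- TRIP = 3,3′-bis(2,4,6-triisopropylphenyl)-1,1′-binaphthyl-2,2′-diyl hydrogen phosphate.
- (R)-TRIP is expected to give (S)-4 in step 1; this is checked by optical rotation against the known alcohol.
- (R)-TRIP is assumed to be the antipode that gives the R diarylmethine centre in step 4. The sense of induction of a new reaction cannot be known in advance; if the first run gives the epimer, (S)-TRIP is used in the same step.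

## Route

Step 1
Reactants: 1 3-phenylpropanal; 2 allylboronic acid pinacol ester
Product: 4 (S)-1-phenylhex-5-en-3-ol, via borate ester 3 (not isolated)
Conditions: (R)-TRIP (5 mol %), 2 (1.2 equiv), PhMe, −30 °C, 4 h; aq. NaHCO3 work-up
Reagents that add atoms: none
Why: Chiral-phosphoric-acid-catalysed aldehyde allylboration through a closed six-membered chair transition state in which the acid hydrogen-bonds the boronate oxygen and the formyl C–H, so the allyl group adds to one aldehyde face and sets the S carbinol centre (about 85–90 % ee expected for this linear aldehyde).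

Step 2
Reactants: 5 4-hydroxybenzaldehyde; 6 vinylmagnesium bromide (CH2=CHMgBr)
Product: 8 racemic 4-(1-hydroxyprop-2-en-1-yl)phenol, via magnesium alkoxide 7 (not isolated)
Conditions: CH2=CHMgBr (3.0 equiv), THF, 0 °C → rt; sat. aq. NH4Cl, 0 °C; used without storage
Reagents that add atoms: none
Why: Grignard 1,2-addition to the aldehyde after the first equivalent has deprotonated the phenol; the new carbinol centre is deliberately racemic because it is destroyed when the quinone methide forms in step 4.

Step 3
Reactants: 4 (S)-1-phenylhex-5-en-3-ol; 8 racemic 4-(1-hydroxyprop-2-en-1-yl)phenol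
Product: 9 (2E,5S)-1-(4-hydroxyphenyl)-7-phenylhept-2-ene-1,5-diol (about 1:1 mixture of C1 epimers)
Conditions: 8 (2.5 equiv), second-generation Hoveyda–Grubbs catalyst [RuCl2(H2IMes)(=CH-C6H4-2-OiPr)] (5 mol %), 2,6-dichloro-1,4-benzoquinone (10 mol %), CH2Cl2, 40 °C; Et3N-deactivated SiO2
Reagents that add atoms: none
Why: Olefin cross-metathesis between a fast-reacting terminal homoallylic alcohol and an excess of the slowly homodimerising secondary allylic alcohol gives the E-disubstituted alkene selectively, with free hydroxyls and phenol tolerated and the S carbinol untouched.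

Step 4
Reactants: 9 (2E,5S)-1-(4-hydroxyphenyl)-7-phenylhept-2-ene-1,5-diol; 10 cardamonin
Product: 12 target, via vinyl para-quinone methide 11 (not isolated)
Conditions: (R)-TRIP (10 mol %), 10 (2.0 equiv), 4 Å MS, CH2Cl2, −20 → 0 °C, 9 added over 4 h by syringe pump
Reagents that add atoms: none
Why: Proposed new method: the phosphoric acid dehydrates either C1 epimer of 9 to the same E-configured vinyl para-quinone methide 11 and then holds 11 (P–OH···O=C) and cardamonin (4′-OH···O=P) in one hydrogen-bonded assembly, so that C3′ of ring A (flanked by two hydroxyls, the less hindered and most nucleophilic carbon) is delivered to one face of the exocyclic benzylic carbon in the 1,6-mode (the remote allylic terminus lies outside the reach of the same template, which disfavours 1,8-addition, and the E-alkene prevents the chain hydroxyl from cyclising), setting the diarylmethine centre R under catalyst control independent of the distant carbinol; the closest known reaction type is the chiral-phosphoric-acid-catalysed Friedel–Crafts 1,6-addition of naphthols and indoles to para-quinone methides generated in situ from para-hydroxybenzyl alcohols, which has not been shown for an alkenyl-extended quinone methide, for an acylphloroglucinol (2′-hydroxychalcone) nucleophile, or in the presence of a free remote carbinol.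

## Compound list

1 | 3-phenylpropanal | O=CCCc1ccccc1 | starting material
2 | allylboronic acid pinacol ester (2-allyl-4,4,5,5-tetramethyl-1,3,2-dioxaborolane) | C=CCB1OC(C)(C)C(C)(C)O1 | starting material
3 | (S)-4,4,5,5-tetramethyl-2-[(1-phenylhex-5-en-3-yl)oxy]-1,3,2-dioxaborolane | C=CC[C@@H](OB1OC(C)(C)C(C)(C)O1)CCc1ccccc1 | intermediate (not isolated)
4 | (S)-1-phenylhex-5-en-3-ol | C=CC[C@@H](O)CCc1ccccc1 | intermediate
5 | 4-hydroxybenzaldehyde | O=Cc1ccc(O)cc1 | starting material
6 | vinylmagnesium bromide | C=C[Mg]Br | starting material
7 | bromomagnesium 4-[1-(bromomagnesiooxy)prop-2-en-1-yl]phenolate (racemic) | C=CC(O[Mg]Br)c1ccc(O[Mg]Br)cc1 | intermediate (not isolated)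
8 | racemic 4-(1-hydroxyprop-2-en-1-yl)phenol | C=CC(O)c1ccc(O)cc1 | intermediate
9 | (2E,5S)-1-(4-hydroxyphenyl)-7-phenylhept-2-ene-1,5-diol (mixture of C1 epimers) | OC(/C=C/C[C@@H](O)CCc1ccccc1)c1ccc(O)cc1 | intermediate
10 | cardamonin, (2E)-1-(2,4-dihydroxy-6-methoxyphenyl)-3-phenylprop-2-en-1-one | COc1cc(O)cc(O)c1C(=O)/C=C/c1ccccc1 | starting material
11 | 4-[(2E,5S)-5-hydroxy-7-phenylhept-2-en-1-ylidene]cyclohexa-2,5-dien-1-one | O=C1C=CC(C=C1)=C/C=C/C[C@@H](O)CCc1ccccc1 | intermediate (not isolated)
12 | (2E)-1-{2,4-dihydroxy-3-[(1R,2E,5S)-5-hydroxy-1-(4-hydroxyphenyl)-7-phenylhept-2-en-1-yl]-6-methoxyphenyl}-3-phenylprop-2-en-1-one | COc1cc(O)c([C@H](/C=C/C[C@@H](O)CCc2ccccc2)c2ccc(O)cc2)c(O)c1C(=O)/C=C/c1ccccc1 | target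

## Step count and risks

Total steps: 4. Longest linear sequence: 3 (1 → 4 → 9 → 12).

Step 1 is left out of the risk list: it is a known reaction on this aldehyde class. A shortfall in ee is corrected downstream, because the minor enantiomer of 4 ends up as a diastereomer of 12 that is removed by chromatography.

**Step 4 (proposed new step).** Possible failures are 1,8-addition at the allylic terminus, attack through C5′ of ring A or through oxygen, double alkylation of cardamonin, oligomerisation of 11, and weak catalyst control at the diarylmethine carbon. The fallback uses known chemistry and sets out from 9 and 10. An achiral Brønsted acid (diphenyl phosphate, 10 mol %, CH2Cl2, 0 °C) effects the biomimetic acid-catalysed Friedel–Crafts alkylation of the phloroglucinol-type ring by the para-hydroxybenzylic allylic alcohol without stereocontrol. This gives 12 together with about an equal amount of its diarylmethine epimer, (2E)-1-{2,4-dihydroxy-3-[(1S,2E,5S)-5-hydroxy-1-(4-hydroxyphenyl)-7-phenylhept-2-en-1-yl]-6-methoxyphenyl}-3-phenylprop-2-en-1-one F1. Because the carbinol is already fixed S, the two are diastereomers and are separated by preparative reversed-phase HPLC. The fallback comes back to the route at 12.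

**Step 3 (cross-metathesis).** Possible failures are ruthenium hydride isomerisation of 8 to the ethyl ketone, ionisation of 8 or 9 on acidic surfaces, and poor conversion. The fallback sets out from 4 and moves the aryl–carbinol bond formation to a 1,2-addition. Cross-metathesis of 4 with crotonaldehyde (5 equiv, same ruthenium catalyst, CH2Cl2, 40 °C) gives the robust (2E,5S)-5-hydroxy-7-phenylhept-2-enal F2. Addition of [4-(tert-butyldimethylsilyloxy)phenyl]magnesium bromide (4-TBSO-C6H4MgBr, 2.2 equiv, THF, −78 °C) gives (2E,5S)-1-[4-(tert-butyldimethylsilyloxy)phenyl]-7-phenylhept-2-ene-1,5-diol F3. Buffered desilylation (Bu4NF, AcOH, THF, 0 °C) then comes back to the route at 9.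

**Step 2 (Grignard addition to the unprotected phenol aldehyde).** Possible failures are sluggish addition to the poorly soluble, deactivated magnesium phenoxide and loss of the acid-labile product on work-up. The fallback sets out from 5 and masks the phenol. Silylation (TBSCl, imidazole, CH2Cl2) gives 4-(tert-butyldimethylsilyloxy)benzaldehyde F4. Vinylmagnesium bromide (1.2 equiv, THF, −78 °C) gives racemic 1-[4-(tert-butyldimethylsilyloxy)phenyl]prop-2-en-1-ol F5. Buffered desilylation (Bu4NF, AcOH, THF, 0 °C) under non-acidic conditions comes back to the route at 8.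

## Further compounds

F1 | step 4 | (2E)-1-{2,4-dihydroxy-3-[(1S,2E,5S)-5-hydroxy-1-(4-hydroxyphenyl)-7-phenylhept-2-en-1-yl]-6-methoxyphenyl}-3-phenylprop-2-en-1-one | COc1cc(O)c([C@@H](/C=C/C[C@@H](O)CCc2ccccc2)c2ccc(O)cc2)c(O)c1C(=O)/C=C/c1ccccc1
F2 | step 3 | (2E,5S)-5-hydroxy-7-phenylhept-2-enal | O=C/C=C/C[C@@H](O)CCc1ccccc1
F3 | step 3 | (2E,5S)-1-[4-(tert-butyldimethylsilyloxy)phenyl]-7-phenylhept-2-ene-1,5-diol (mixture of C1 epimers) | OC(/C=C/C[C@@H](O)CCc1ccccc1)c1ccc(O[Si](C)(C)C(C)(C)C)cc1
F4 | step 2 | 4-(tert-butyldimethylsilyloxy)benzaldehyde | O=Cc1ccc(O[Si](C)(C)C(C)(C)C)cc1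
F5 | step 2 | racemic 1-[4-(tert-butyldimethylsilyloxy)phenyl]prop-2-en-1-ol | C=CC(O)c1ccc(O[Si](C)(C)C(C)(C)C)cc1
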